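At early times the north-west and east runs have lost about the same starting material by 0.0833 d, 33.8% and 34.2%. Yet the east run, with its larger charge of second reagent, holds more target, 20.6% against 13.5%. So the second reagent seems to act after the starting material has gone, through something I do not read.

| flask | starting material | partner | second reagent | remark | time |
|---|---|---|---|---|---|
| north-west | 0.050 M | 0.0525 M (fed, over 2.0 h) | 0.034 M | run made earlier; the fed solution adds 1.0 times the starting volume |  |
| east | 0.050 M | 0.0525 M (fed, over 2.0 h) | 0.075 M | run made earlier; the fed solution adds 1.0 times the starting volume |  |
| west | 0.050 M | 0.10 M (fed, over 2.0 h) | 0.050 M | run made earlier; the fed solution adds 1.0 times the starting volume |  |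
| flask | 0.050 M | 0.0525 M (fed, over 2.0 h) | 0.0500 M | the fed solution adds 1.0 times the starting volume | 15 d |

| run | time / d | target / % | starting material / % |
|---|---|---|---|
| north-west | 0.0833 | 13.5 | 66.2 |
| north-west | 0.417 | 29.0 | 18.3 |
| north-west | 2.08 | 0.4 | 2.7 |
| north-west | 10.0 | 0 | 0 |
| east | 0.0833 | 20.6 | 65.8 |
| east | 0.417 | 37.2 | 17.6 |
| east | 2.08 | 1.5 | 2.1 |
| east | 10.0 | 0.1 | 0 |
| west | 0.0833 | 28.0 | 44.5 |
| west | 0.417 | 38.3 | 1.9 |
| west | 2.08 | 1.2 | 0.8 |
| west | 10.0 | 0.9 | 0.8 |

(each reading ± 0.5 percentage points)

- charges are per starting volume, the dose included; the dosed solution carries all of it
- the earlier runs were read with a standard deviation of 0.5 percentage points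

- time, not beyond 15 d, at which the flask holds most target
- the amount of target, in percent of the starting material charged, at that time

How fast does target leave once it is made? In the east run it falls from 37.2% at 0.417 d to 1.5% at 2.08 d. I read that as a first-order decay with a leak constant L, the fraction of the target lost per day, of 1.93 /d. The west run reads 2.08 /d. Target rises while making beats L times target, and it peaks where the two are equal.

How high is that peak? The flask's second reagent lies between the north-west and east charges, so in proportion it should hold about 32.2% at 0.417 d.

The forecast puts the peak at 0.27 d with 35%, and says “The 10 h value already lies past the maximum.” I take its time. Going back from 0.417 d to that time with L and nothing made meanwhile lifts 32.2% to 42.8%, so I expect a peak between those two figures.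

The flask peaks at 40.9% at 0.267 d, 5.9 points above the forecast and below my top figure.

    starting material + partner → intermediate (k = 17.3 /M/h)
    second reagent + intermediate → target (k = 45.8 /M/h)
    target → over-reaction product (k = 0.125 /h)

At that time 27.4% of the starting material and 11.5% as intermediate still stand. From the peak, L alone gives 24.4% at 0.533 d, and the flask holds 30.0%. My L is an estimate read from the runs, and reckoned with it the flask's peak stands for a loss of 0.789 /d of the charge. The neighbour flask with 0.032 M of partner peaks at 30.1%, for which the same estimate reckons 0.581 /d.

All runs are simulated on assumed constants; scatter was added.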